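## Analysis of the target

Target 15 is a cyclised diarylheptanoid built on a tetrahydropyran, numbered here O1, C2, C3, C4, C5, C6. C2 carries a 2-(4-hydroxy-3-methoxyphenyl)ethyl chain, C4 a hydroxyl and C6 a 3,4-dihydroxy-5-methoxyphenyl ring. The stereocentres are 2S, 4R and 6S; all three substituents lie on one face, so all are equatorial in the chair and 15 is the most stable diastereomer. Only one centre therefore has to be set in the absolute sense: C2 can be relayed from it by equilibration and C4 by the facial bias of the chair. The sensitive groups are the three phenols (one an oxidation-prone catechol) and the C6–O1 bond, a benzylic ether on a trioxygenated arene that can ionise under acid or be cleaved by hydrogenolysis. The difficulty is to set C6 with absolute control at an ionisable benzylic position, to keep it, and to tell the two differently oxygenated aryl ends apart. The plan rests on one feature: C3–C4–C5 is an acetone unit, oxygenated at C4, flanked by C2 and C6, which are both bonded to O1 and so stand at the aldehyde oxidation level. The ring can therefore be assembled from two aldehydes bridged by an acetoacetate dienolate whose ester, on C3, is removed afterwards.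

## Retrosynthetic reasoning

15 from 14. The three phenolic O–benzyl bonds are cut last. Benzyl ethers are inert to the Lewis acid, the amine buffer, hot chloride and hydride used earlier, and they fall in one neutral operation. The forward step must cleave three aryl benzyl ethers without touching the benzylic C6–O1 bond.

14 from 13. The C4–H bond is cut, so C4 stays a ketone until the ring exists. In chair 13, with both C2 and C6 substituents equatorial, a small hydride should add axially and give the equatorial 4R alcohol, so no reagent control is needed.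

13 from 12. The C3–ester bond is cut. The ester is a traceless activating group: it makes C3 acidic enough for condensation and makes the ring closure reversible. The forward step must remove it without disturbing C2 or C6.

12 from 2, 5 and 8. Three ring bonds are cut: O1–C2 (conjugate addition of the C6 hydroxyl in 11), C2–C3 (condensation of 10 with 8) and C5–C6 (aldol of 2 with the terminal carbon of 5, giving 9 and then 10). Each cut ends at the carbonyl carbon of a simple aldehyde, and C3 and C5 become the two nucleophilic ends of one four-carbon reagent. That reagent is unsymmetrical: its terminal carbon reacts first under a chiral Lewis acid, its central methylene second under an amine buffer, so each aldehyde goes to a defined side. The aryl aldehyde 2 is used in the aldol because it cannot enolise, because aryl aldehydes respond best to this kind of catalyst, and because C6 then lies outside the reversible step. The gain is the ring, three bonds and two stereocentres in one flask. The forward reaction must control the face of 2 and let C2 settle cis to C6.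

2 from 1; 5 from 4 from 3; 8 from 7 from 6. These are protecting-group and oxidation-level adjustments: double O-benzylation of 1, two successive O-silylations of 3, and benzylation then partial reduction of 6. They are cut this way so that each key-step component is one or two routine steps from a catalogue compound.

## Alternatives that were turned down

Alternative 1: Dithiane linchpin.
- Disconnection: C3–C4 and C4–C5, with C4 as an acyl dianion equivalent; no ring bond is cut.
- Forward key step: lithiated 2-(tert-butyldimethylsilyl)-1,3-dithiane A1 opens the terminal epoxide (S)-2-[2-(4-benzyloxy-3-methoxyphenyl)ethyl]oxirane A2 at its CH2 group (C3–C4). A 1,4-Brook shift moves silicon to the new alkoxide and regenerates a dithiane anion, which opens the racemic aryl oxirane A3 (C4–C5) to give the open-chain dithiane A4.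
- For: C2 comes from a resolved epoxide, which is more secure in the absolute sense than a centre set by a catalytic aldol on an electron-rich aldehyde. A3 can be racemic because C6 can be corrected later by ionisation and ring closure under thermodynamic control. Three fragments are joined in one flask.
- Against: the key step closes no ring and fixes one stereocentre. A3 is a styrene-type oxide on a trioxygenated arene, prone to attack at the benzylic carbon and to rearrangement to an arylacetaldehyde, so the second opening is regiochemically insecure. A4 must still be desilylated, cyclised through the benzylic cation, freed from the dithiane in the presence of three electron-rich arenes, reduced and deprotected. A2 and A3 each cost several steps from 8 and 2.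
- Comparison: Alternative 1 is stronger on security of absolute configuration. The chosen plan gives the ring, three bonds and two stereocentres in one operation, at roughly half the step count.

Alternative 2: Allyl-cation cyclisation.
- Disconnection: O1–C2 only, leading back to the acyclic heptenediol monosilyl ether A6, in which C4 and C6 are already set and the aryl-bearing allylic carbinol is stereorandom.
- Forward key step: the hydrated Lewis acid FeCl3·6H2O A5 ionises the allylic alcohol of A6 to a 1-arylallyl cation. The C6 hydroxyl captures the terminus remote from the aryl ring and closes the all-cis 2-styryl tetrahydropyran A7.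
- For: the closure is stereoconvergent, the catalyst is cheap, and one final hydrogenation would saturate the styrene and remove the benzyl ethers together.
- Against: A6 holds two ionisable carbinols. The one that must survive, C6, sits on the more electron-rich ring, so the same Lewis acid can ionise it and erase the configuration from which C2 is relayed. The silyl ether may not survive the hydrated Lewis acid. The key step forms one bond and one stereocentre, and C4 and C6 must be installed beforehand as a differentiated anti-1,3-diol by separate asymmetric operations, which takes the route well past ten steps.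
- Comparison: Alternative 2 is stronger in that its closure tolerates a stereorandom centre. The chosen plan closes the ring under an amine buffer in which C6 cannot ionise, needs no C4 stereocentre before the ring exists, and is much shorter.

Alternative 3: Petasis–Ferrier rearrangement.
- Disconnection: C5–C6, from the cis-4-methylene-1,3-dioxane A9. A9 comes from (S)-5-(4-benzyloxy-3-methoxyphenyl)-3-hydroxypentanoic acid A8 and aldehyde 2 by acetalisation to the dioxanone and carbonyl methylenation.
- Forward key step: Me2AlCl A10 cleaves the acetal C–O bond next to the enol ether. The aluminium enolate and the aryl-stabilised oxocarbenium ion recombine through a chair to give the cis-pyranone A11, which is identical with 13.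
- For: it reaches 13 without an ester and without a hot decarboxylation. The cis relationship is inherited from the cis acetal and the chair transition state. The electron-rich aryl group helps by stabilising the oxocarbenium ion. C2 comes from a β-hydroxy acid accessible in high enantiopurity by well-tried asymmetric reduction. On stereochemical reliability it is at least the equal of the chosen plan and probably better.
- Against: A8 needs its own asymmetric step and chain construction from 8. Acetalisation, methylenation beside an acid-labile aryl acetal, and a rearrangement with a stoichiometric aluminium Lewis acid add three linear operations. 13 would be reached in about seven or eight steps, against two operations (steps 6 and 7) from the same aldehydes.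
- Comparison: the chosen plan accepts a less certain key step in exchange for this economy and for full convergence.

Key step: step 6

Assumption: the catalyst formed from Ti(OiPr)4 and (S)-BINOL is taken to deliver the dienolate to the Si face of aldehyde 2, by analogy with related titanium–binaphthol additions to aryl aldehydes; if the opposite sense were found, (R)-BINOL would be used and nothing else would change.

## Route

Step 1
Reactants: 1 3,4-dihydroxy-5-methoxybenzaldehyde
Product: 2 3,4-bis(benzyloxy)-5-methoxybenzaldehyde
Conditions: BnBr, K2CO3, DMF, 60 °C, N2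
Reagents that add atoms: benzyl bromide, BrCc1ccccc1
Why: Williamson etherification of both phenols; the aldehyde has no α-hydrogen and is inert to carbonate, and nitrogen protects the catechol dianion from air.

Step 2
Reactants: 3 methyl acetoacetate
Product: 4 methyl 3-(trimethylsilyloxy)but-2-enoate (E/Z mixture)
Conditions: TMSCl, Et3N, hexane, rt
Reagents that add atoms: chlorotrimethylsilane, C[Si](C)(C)Cl
Why: O-silylation of the enol form of the β-keto ester (silyl enol ether formation); the alkene geometry is lost in the next step and does not matter.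

Step 3
Reactants: 4 methyl 3-(trimethylsilyloxy)but-2-enoate
Product: 5 1-methoxy-1,3-bis(trimethylsilyloxy)buta-1,3-diene
Conditions: LiN(iPr)2 (LDA), THF, −78 °C; TMSCl, −78 °C → rt; non-aqueous work-up
Reagents that add atoms: chlorotrimethylsilane, C[Si](C)(C)Cl
Why: Kinetic γ-deprotonation of the vinylogous ester gives the extended dienolate, which the hard silyl chloride traps on oxygen (silyl ketene acetal formation); the diene is moisture-sensitive and should be used freshly distilled.

Step 4
Reactants: 6 3-(4-hydroxy-3-methoxyphenyl)propanoic acid
Product: 7 benzyl 3-(4-benzyloxy-3-methoxyphenyl)propanoate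
Conditions: BnBr, K2CO3, DMF, 60 °C
Reagents that add atoms: benzyl bromide, BrCc1ccccc1
Why: Carboxylate and phenoxide are both alkylated under Williamson conditions, which protects the phenol and activates the acid for reduction in one operation.

Step 5
Reactants: 7 benzyl 3-(4-benzyloxy-3-methoxyphenyl)propanoate
Product: 8 3-(4-benzyloxy-3-methoxyphenyl)propanal
Conditions: iBu2AlH (DIBAL-H), CH2Cl2, −78 °C; MeOH, aq. Rochelle salt
Reagents that add atoms: none
Why: Partial ester reduction; the tetrahedral aluminium hemiacetal is stable at −78 °C and releases the aldehyde only on work-up, after the hydride has been quenched.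

Step 6
Reactants: 2 3,4-bis(benzyloxy)-5-methoxybenzaldehyde; 5 1-methoxy-1,3-bis(trimethylsilyloxy)buta-1,3-diene; 8 3-(4-benzyloxy-3-methoxyphenyl)propanal
Product: 12 methyl (2S,6S)-6-[3,4-bis(benzyloxy)-5-methoxyphenyl]-2-[2-(4-benzyloxy-3-methoxyphenyl)ethyl]-4-hydroxy-5,6-dihydro-2H-pyran-3-carboxylate (enol form of the 4-oxotetrahydropyran-3-carboxylate), via bis-silyl aldol adduct 9 (not isolated), via δ-hydroxy-β-keto ester 10 (not isolated), via alkylidene keto ester 11 (not isolated)
Conditions: Ti(OiPr)4 (10 mol %), (S)-BINOL (10 mol %), 4 Å MS, THF, −78 °C → rt; TFA, −78 °C; piperidine (excess over TFA), AcOH, then 8, 0 °C → rt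
Reagents that add atoms: none
Why: This is a Maitland–Japp assembly; its closest known form is the vinylogous Mukaiyama aldol of a bis-silyl acetoacetate dienolate followed by Knoevenagel condensation and oxa-Michael closure of the δ-hydroxy-β-keto ester. The catalyst formed from Ti(OiPr)4 and (S)-BINOL activates aldehyde 2, and the terminal CH2 of 5, its only unhindered nucleophilic carbon, adds to the Si face, forming C5–C6 and giving 9 with C6 in the S configuration under catalyst control. TFA at −78 °C removes both silyl groups to give 10 and is neutralised by piperidine before the flask is warmed, so the electron-rich benzylic carbinol is not exposed to acid at a temperature at which it could ionise. Piperidinium acetate then condenses the doubly activated C3 methylene of 10 with aldehyde 8 (C2–C3); 8 is added only after 2 has been consumed, so the two aldehydes cannot exchange roles, and 11 forms as an E/Z mixture. The C6 hydroxyl adds to the alkylidene keto ester of 11 in a 6-endo-trig oxa-Michael closure (O1–C2), which forms the only ring. This closure is reversible through the stabilised β-dicarbonyl enolate, so C2 settles under thermodynamic control in the S configuration, with the arylethyl chain equatorial and cis to the equatorial aryl group at C6. C6 itself is not at risk, because C5 is too weakly acidic under the amine buffer to trigger elimination of O1. The selectivities needed are terminal over internal attack of the dienolate (inherent in the silyl dienol ether), condensation at C3 and not C5 (secured by the ester), and 2,6-cis (secured by reversibility).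

Step 7
Reactants: 12 methyl (2S,6S)-6-[3,4-bis(benzyloxy)-5-methoxyphenyl]-2-[2-(4-benzyloxy-3-methoxyphenyl)ethyl]-4-hydroxy-5,6-dihydro-2H-pyran-3-carboxylate
Product: 13 (2S,6S)-6-[3,4-bis(benzyloxy)-5-methoxyphenyl]-2-[2-(4-benzyloxy-3-methoxyphenyl)ethyl]tetrahydro-4H-pyran-4-one
Conditions: LiCl, DMSO, H2O, 130 °C
Reagents that add atoms: none
Why: Krapcho demethoxycarbonylation: chloride attacks the ester methyl group, the β-keto carboxylate loses carbon dioxide and the enolate is protonated by water. No stereocentre is formed, and because the cis isomer with both substituents equatorial is the thermodynamic one, any retro-oxa-Michael opening at C2 should return the same isomer.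

Step 8
Reactants: 13 (2S,6S)-6-[3,4-bis(benzyloxy)-5-methoxyphenyl]-2-[2-(4-benzyloxy-3-methoxyphenyl)ethyl]tetrahydro-4H-pyran-4-one
Product: 14 (2S,4R,6S)-6-[3,4-bis(benzyloxy)-5-methoxyphenyl]-2-[2-(4-benzyloxy-3-methoxyphenyl)ethyl]tetrahydro-2H-pyran-4-ol
Conditions: NaBH4, MeOH/THF, −20 → 0 °C
Reagents that add atoms: none
Why: Hydride reduction of a conformationally locked cyclic ketone; the small hydride should add axially to the chair in which both C2 and C6 substituents are equatorial, giving the equatorial 4R alcohol cis to both.

Step 9
Reactants: 14 (2S,4R,6S)-6-[3,4-bis(benzyloxy)-5-methoxyphenyl]-2-[2-(4-benzyloxy-3-methoxyphenyl)ethyl]tetrahydro-2H-pyran-4-ol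
Product: 15 (2S,4R,6S)-6-(3,4-dihydroxy-5-methoxyphenyl)-2-[2-(4-hydroxy-3-methoxyphenyl)ethyl]tetrahydro-2H-pyran-4-ol
Conditions: H2 (1 atm), 10% Pd/C, EtOAc/MeOH, rt; work-up under N2
Reagents that add atoms: none
Why: Catalytic hydrogenolysis of three aryl benzyl ethers; these should cleave far faster than the secondary, ring-bound benzylic C6–O1 ether, so the reaction is stopped once three equivalents of hydrogen are taken up, and the neutral medium leaves all three stereocentres untouched.

## Compound list

1 | 3,4-dihydroxy-5-methoxybenzaldehyde | COc1cc(C=O)cc(O)c1O | starting material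
2 | 3,4-bis(benzyloxy)-5-methoxybenzaldehyde | COc1cc(C=O)cc(OCc2ccccc2)c1OCc1ccccc1 | intermediate
3 | methyl acetoacetate | COC(=O)CC(C)=O | starting material
4 | methyl 3-(trimethylsilyloxy)but-2-enoate (E/Z mixture) | COC(=O)C=C(C)O[Si](C)(C)C | intermediate
5 | 1-methoxy-1,3-bis(trimethylsilyloxy)buta-1,3-diene | COC(O[Si](C)(C)C)=CC(=C)O[Si](C)(C)C | intermediate
6 | 3-(4-hydroxy-3-methoxyphenyl)propanoic acid | COc1cc(CCC(=O)O)ccc1O | starting material
7 | benzyl 3-(4-benzyloxy-3-methoxyphenyl)propanoate | COc1cc(CCC(=O)OCc2ccccc2)ccc1OCc1ccccc1 | intermediate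
8 | 3-(4-benzyloxy-3-methoxyphenyl)propanal | COc1cc(CCC=O)ccc1OCc1ccccc1 | intermediate
9 | methyl (5S)-5-[3,4-bis(benzyloxy)-5-methoxyphenyl]-3,5-bis(trimethylsilyloxy)pent-2-enoate | COC(=O)C=C(O[Si](C)(C)C)C[C@H](O[Si](C)(C)C)c1cc(OCc2ccccc2)c(OCc2ccccc2)c(OC)c1 | intermediate (not isolated)
10 | methyl (5S)-5-[3,4-bis(benzyloxy)-5-methoxyphenyl]-5-hydroxy-3-oxopentanoate | COC(=O)CC(=O)C[C@H](O)c1cc(OCc2ccccc2)c(OCc2ccccc2)c(OC)c1 | intermediate (not isolated)
11 | methyl (5S)-2-[3-(4-benzyloxy-3-methoxyphenyl)propylidene]-5-[3,4-bis(benzyloxy)-5-methoxyphenyl]-5-hydroxy-3-oxopentanoate (E/Z mixture) | COC(=O)C(=CCCc1ccc(OCc2ccccc2)c(OC)c1)C(=O)C[C@H](O)c1cc(OCc2ccccc2)c(OCc2ccccc2)c(OC)c1 | intermediate (not isolated)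
12 | methyl (2S,6S)-6-[3,4-bis(benzyloxy)-5-methoxyphenyl]-2-[2-(4-benzyloxy-3-methoxyphenyl)ethyl]-4-hydroxy-5,6-dihydro-2H-pyran-3-carboxylate | COc1cc(CC[C@H]2C(C(=O)OC)=C(O)C[C@@H](c3cc(OCc4ccccc4)c(OCc4ccccc4)c(OC)c3)O2)ccc1OCc1ccccc1 | intermediate
13 | (2S,6S)-6-[3,4-bis(benzyloxy)-5-methoxyphenyl]-2-[2-(4-benzyloxy-3-methoxyphenyl)ethyl]tetrahydro-4H-pyran-4-one | COc1cc(CC[C@H]2CC(=O)C[C@@H](c3cc(OCc4ccccc4)c(OCc4ccccc4)c(OC)c3)O2)ccc1OCc1ccccc1 | intermediate
14 | (2S,4R,6S)-6-[3,4-bis(benzyloxy)-5-methoxyphenyl]-2-[2-(4-benzyloxy-3-methoxyphenyl)ethyl]tetrahydro-2H-pyran-4-ol | COc1cc(CC[C@H]2C[C@@H](O)C[C@@H](c3cc(OCc4ccccc4)c(OCc4ccccc4)c(OC)c3)O2)ccc1OCc1ccccc1 | intermediate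
15 | (2S,4R,6S)-6-(3,4-dihydroxy-5-methoxyphenyl)-2-[2-(4-hydroxy-3-methoxyphenyl)ethyl]tetrahydro-2H-pyran-4-ol | COc1cc(CC[C@H]2C[C@@H](O)C[C@@H](c3cc(O)c(O)c(OC)c3)O2)ccc1O | target

## Step count and risk

Total step count: 9. Longest linear sequence: 6 steps (steps 2, 3, 6, 7, 8, 9, or equally steps 4, 5, 6, 7, 8, 9).

Step 6 (key step).
- What may go wrong: insufficient conversion or facial selectivity in the aldol, because 2 is an electron-rich and therefore weakly electrophilic aldehyde; and self-condensation of the enolisable aldehyde 8, or incomplete condensation, in a medium that still holds titanium alkoxide and ammonium trifluoroacetate.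
- Fallback: it sets out from 2 and rejoins the route at 10, which is then isolated. The catalytic aldol is replaced by an auxiliary-controlled acetate aldol. The titanium enolate (TiCl4, iPr2NEt, CH2Cl2, −78 °C) of the catalogue reagent 3-acetyl-(R)-4-benzyl-1,3-thiazolidine-2-thione adds to 2 to give (R)-4-benzyl-3-{(3S)-3-[3,4-bis(benzyloxy)-5-methoxyphenyl]-3-hydroxypropanoyl}-1,3-thiazolidine-2-thione F1. The chelated chair transition state is expected to give the S carbinol, the minor diastereomer is removed by chromatography, and the S auxiliary would be used if the sense proved opposite. Potassium methyl malonate with MgCl2 and imidazole in THF then displaces the auxiliary with decarboxylation and gives 10. 10 and 8 are condensed in a separate, titanium-free flask under piperidinium acetate with molecular sieves to reach 12.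

Step 7.
- What may go wrong: at 130 °C in a medium that turns basic, retro-oxa-Michael opening can occur on either side of the ketone. Opening and re-closure through a trans isomer would erode the cis geometry and, by passing C2 and C6 through the open form in turn, the enantiomeric purity; elimination to open-chain enones is also possible.
- Fallback: it sets out from 2 and 8 and rejoins the route at 13. The methyl ester is replaced by an allyl ester so that decarboxylation runs at room temperature without base. Allyl acetoacetate is silylated (TMSCl, Et3N) to allyl 3-(trimethylsilyloxy)but-2-enoate F2 and then (LDA, TMSCl) to 1-allyloxy-1,3-bis(trimethylsilyloxy)buta-1,3-diene F3. The assembly of step 6 with 2 and 8 gives allyl (2S,6S)-6-[3,4-bis(benzyloxy)-5-methoxyphenyl]-2-[2-(4-benzyloxy-3-methoxyphenyl)ethyl]-4-hydroxy-5,6-dihydro-2H-pyran-3-carboxylate F4. Pd(PPh3)4 (zerovalent palladium) with morpholine in THF at room temperature ionises the allyl ester, the β-keto acid loses carbon dioxide, and 13 results.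

Step 9.
- What may go wrong: over-reduction by hydrogenolytic cleavage of the ring C6–O1 bond, which is itself a benzylic ether, before the third benzyl group has gone; and air oxidation of the liberated catechol during isolation.
- Fallback: it sets out from 1 and 6 and rejoins the route at 15. The phenols are carried as allyl ethers, which are removed without hydrogen. Allyl bromide and K2CO3 convert 1 into 3,4-bis(allyloxy)-5-methoxybenzaldehyde F5 and 6 into allyl 3-(4-allyloxy-3-methoxyphenyl)propanoate F6. DIBAL-H reduces F6 to 3-(4-allyloxy-3-methoxyphenyl)propanal F7. The assembly of step 6 with 5 gives the tris-allyl keto ester F8. LiCl in wet DMSO at 130 °C, which is below the onset of aryl allyl ether Claisen rearrangement, gives the tris-allyl pyranone F9, and NaBH4 gives the tris-allyl pyranol F10. Pd(PPh3)4 (zerovalent palladium) with morpholine in THF then transfers the three allyl groups to the amine and releases 15.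

Step 5.
- What may go wrong: over-reduction of the aldehyde to the primary alcohol if the aluminium hemiacetal collapses before the quench.
- Fallback: it sets out from 7 and rejoins the route at 8. LiAlH4 in THF at 0 °C reduces 7 fully to 3-(4-benzyloxy-3-methoxyphenyl)propan-1-ol F11, and Dess–Martin periodinane in CH2Cl2 oxidises F11 to 8.

## Further compounds

F1 | step 6 | (R)-4-benzyl-3-{(3S)-3-[3,4-bis(benzyloxy)-5-methoxyphenyl]-3-hydroxypropanoyl}-1,3-thiazolidine-2-thione | O=C(C[C@H](O)c1cc(OCc2ccccc2)c(OCc2ccccc2)c(OC)c1)N1C(=S)SC[C@H]1Cc1ccccc1
F2 | step 7 | allyl 3-(trimethylsilyloxy)but-2-enoate (E/Z mixture) | C=CCOC(=O)C=C(C)O[Si](C)(C)C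
F3 | step 7 | 1-allyloxy-1,3-bis(trimethylsilyloxy)buta-1,3-diene | C=CCOC(O[Si](C)(C)C)=CC(=C)O[Si](C)(C)C
F4 | step 7 | allyl (2S,6S)-6-[3,4-bis(benzyloxy)-5-methoxyphenyl]-2-[2-(4-benzyloxy-3-methoxyphenyl)ethyl]-4-hydroxy-5,6-dihydro-2H-pyran-3-carboxylate | COc1cc(CC[C@H]2C(C(=O)OCC=C)=C(O)C[C@@H](c3cc(OCc4ccccc4)c(OCc4ccccc4)c(OC)c3)O2)ccc1OCc1ccccc1
F5 | step 9 | 3,4-bis(allyloxy)-5-methoxybenzaldehyde | COc1cc(C=O)cc(OCC=C)c1OCC=C
F6 | step 9 | allyl 3-(4-allyloxy-3-methoxyphenyl)propanoate | COc1cc(CCC(=O)OCC=C)ccc1OCC=C
F7 | step 9 | 3-(4-allyloxy-3-methoxyphenyl)propanal | COc1cc(CCC=O)ccc1OCC=C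
F8 | step 9 | methyl (2S,6S)-2-[2-(4-allyloxy-3-methoxyphenyl)ethyl]-6-[3,4-bis(allyloxy)-5-methoxyphenyl]-4-hydroxy-5,6-dihydro-2H-pyran-3-carboxylate | COc1cc(CC[C@H]2C(C(=O)OC)=C(O)C[C@@H](c3cc(OCC=C)c(OCC=C)c(OC)c3)O2)ccc1OCC=C
F9 | step 9 | (2S,6S)-2-[2-(4-allyloxy-3-methoxyphenyl)ethyl]-6-[3,4-bis(allyloxy)-5-methoxyphenyl]tetrahydro-4H-pyran-4-one | COc1cc(CC[C@H]2CC(=O)C[C@@H](c3cc(OCC=C)c(OCC=C)c(OC)c3)O2)ccc1OCC=C
F10 | step 9 | (2S,4R,6S)-2-[2-(4-allyloxy-3-methoxyphenyl)ethyl]-6-[3,4-bis(allyloxy)-5-methoxyphenyl]tetrahydro-2H-pyran-4-ol | COc1cc(CC[C@H]2C[C@@H](O)C[C@@H](c3cc(OCC=C)c(OCC=C)c(OC)c3)O2)ccc1OCC=C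
F11 | step 5 | 3-(4-benzyloxy-3-methoxyphenyl)propan-1-ol | COc1cc(CCCO)ccc1OCc1ccccc1
A1 | alternative 1 | 2-(tert-butyldimethylsilyl)-1,3-dithiane | CC(C)(C)[Si](C)(C)C1SCCCS1
A2 | alternative 1 | (S)-2-[2-(4-benzyloxy-3-methoxyphenyl)ethyl]oxirane | COc1cc(CC[C@H]2CO2)ccc1OCc1ccccc1
A3 | alternative 1 | 2-[3,4-bis(benzyloxy)-5-methoxyphenyl]oxirane (racemic) | COc1cc(C2CO2)cc(OCc2ccccc2)c1OCc1ccccc1
A4 | alternative 1 | 2-{(2S)-4-(4-benzyloxy-3-methoxyphenyl)-2-[(tert-butyldimethylsilyl)oxy]butyl}-2-{2-[3,4-bis(benzyloxy)-5-methoxyphenyl]-2-hydroxyethyl}-1,3-dithiane (both carbinol epimers) | COc1cc(CC[C@H](O[Si](C)(C)C(C)(C)C)CC2(SCCCS2)CC(O)c2cc(OCc3ccccc3)c(OCc3ccccc3)c(OC)c2)ccc1OCc1ccccc1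
A5 | alternative 2 | iron trichloride hexahydrate, FeCl3·6H2O | [Fe+3].[Cl-].[Cl-].[Cl-].O.O.O.O.O.O
A6 | alternative 2 | (2E,5R,7S)-1-(4-benzyloxy-3-methoxyphenyl)-7-[3,4-bis(benzyloxy)-5-methoxyphenyl]-5-[(tert-butyldimethylsilyl)oxy]hept-2-ene-1,7-diol (both C1 epimers) | COc1cc(C(O)/C=C/C[C@@H](O[Si](C)(C)C(C)(C)C)C[C@H](O)c2cc(OCc3ccccc3)c(OCc3ccccc3)c(OC)c2)ccc1OCc1ccccc1
A7 | alternative 2 | all-cis 2-[3,4-bis(benzyloxy)-5-methoxyphenyl]-6-[(E)-2-(4-benzyloxy-3-methoxyphenyl)ethenyl]-4-[(tert-butyldimethylsilyl)oxy]tetrahydropyran | COc1cc(/C=C/[C@H]2C[C@@H](O[Si](C)(C)C(C)(C)C)C[C@@H](c3cc(OCc4ccccc4)c(OCc4ccccc4)c(OC)c3)O2)ccc1OCc1ccccc1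
A8 | alternative 3 | (S)-5-(4-benzyloxy-3-methoxyphenyl)-3-hydroxypentanoic acid | COc1cc(CC[C@H](O)CC(=O)O)ccc1OCc1ccccc1
A9 | alternative 3 | cis-2-[3,4-bis(benzyloxy)-5-methoxyphenyl]-6-[2-(4-benzyloxy-3-methoxyphenyl)ethyl]-4-methylene-1,3-dioxane | C=C1C[C@H](CCc2ccc(OCc3ccccc3)c(OC)c2)O[C@H](c2cc(OCc3ccccc3)c(OCc3ccccc3)c(OC)c2)O1
A10 | alternative 3 | dimethylaluminium chloride, Me2AlCl | C[Al](C)Cl
A11 | alternative 3 | (2S,6S)-6-[3,4-bis(benzyloxy)-5-methoxyphenyl]-2-[2-(4-benzyloxy-3-methoxyphenyl)ethyl]tetrahydro-4H-pyran-4-one (identical with 13) | COc1cc(CC[C@H]2CC(=O)C[C@@H](c3cc(OCc4ccccc4)c(OCc4ccccc4)c(OC)c3)O2)ccc1OCc1ccccc1
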